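In Sunday's readings the isomer of the product gains more than the target late on: between 2.00 h and 4.00 h the target goes from 22.1 % to 22.7 %, the isomer from 5.4 % to 8.0 %. Wednesday's run shows the same pattern: between 50.0 min and 120 min the target goes from 24.0 % to 25.9 %, the isomer from 2.9 % to 8.5 %.

| flask | starting material | temperature | remark | time |
|---|---|---|---|---|
| Sunday's | 0.75 M | 44 °C | run made earlier |  |
| Wednesday's | 1.1 M | 52 °C | run made earlier |  |
| midnight | 1.5 M | 40 °C |  | 3.0 h |
| dusk | 1.5 M |  | at 55 °C until 40 min, from then on at 40 °C | 3.0 h |
| autumn | 1.5 M | 55 °C |  | 3.0 h |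

Sunday's run (percent of the starting material charged)

| time / h | target / % | isomer of the product / % |
|---|---|---|
| 0.500 | 9.1 | 1.3 |
| 1.00 | 17.0 | 3.3 |
| 1.50 | 21.6 | 2.7 |
| 2.00 | 22.1 | 5.4 |
| 2.50 | 21.1 | 5.4 |
| 3.00 | 21.8 | 8.4 |
| 4.00 | 22.7 | 8.0 |

Wednesday's run (percent of the starting material charged)

| time / min | target / % | isomer of the product / % |
|---|---|---|
| 8.00 | 4.5 | 2.5 |
| 15.0 | 11.2 | 0 |
| 20.0 | 16.2 | 0.9 |
| 30.0 | 19.5 | 1.9 |
| 50.0 | 24.0 | 2.9 |
| 80.0 | 25.7 | 8.4 |
| 120 | 25.9 | 8.5 |

(standard deviation of a reading: 1 percentage point)

- in percentages every species weighs as the starting material in it: one self-condensation product counts as two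
- the numbers in the tables scatter with a standard deviation of 1 percentage point
- candidate steps: starting material -> intermediate; intermediate <-> target; intermediate <-> isomer of the product; 2 starting material -> self-condensation product

1. which flask leads in share of target in all that became target or isomer of the product ("all alike" within 1.5 percentage points) (midnight / dusk / autumn / all alike)
2. share of target in all that became target or isomer of the product, midnight
3. share of target in all that became target or isomer of the product, dusk
4. share of target in all that became target or isomer of the product, autumn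

Take the target as in balance with the intermediate and the isomer as a slow leak, which is kinetic control slowly giving way to thermodynamic control. Then [isomer of the product]/[target] climbs steadily with time. Divide that ratio at the last reading by its time: Sunday's run at 44 °C gives 0.0881 h⁻¹, and Wednesday's at 52 °C gives 0.164 h⁻¹. Each reading scatters by 1 percentage point, so both are rough. Letting every degree multiply the rate by the same factor, I get 0.207 h⁻¹ at 55 °C and 0.0646 h⁻¹ at 40 °C. This rate of climb is the isomer clock, and the share of target is one over one plus clock times time.

That gives me 83.8 % for midnight and 61.7 % for autumn. Dusk runs the hot clock for 40 min and the cool clock for the rest, which gives 77.6 %. So midnight should lead.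

The forecast also puts midnight first, with 81 %, 76 % and 75 % for midnight, dusk and autumn, expecting “a roughly temperature-independent ratio”, and in autumn it stands above mine.

The flask gives 83.2 % for midnight, 71.2 % for dusk and 60.8 % for autumn, so midnight leads.

    starting material → intermediate (k = 2.50 × 10⁻⁴ s⁻¹, Ea = 89.0 kJ mol⁻¹)
    intermediate ⇌ target (K = 0.500, k = 2.40 × 10⁻⁴ s⁻¹, Ea = 99.0 kJ mol⁻¹, ΔH = 30.0 kJ mol⁻¹)
    intermediate ⇌ isomer of the product (K = 2.60, k = 1.10 × 10⁻⁵ s⁻¹, Ea = 107 kJ mol⁻¹, ΔH = −62.0 kJ mol⁻¹)
    2 starting material → self-condensation product (k = 1.60 × 10⁻⁴ M⁻¹ s⁻¹, Ea = 77.0 kJ mol⁻¹)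
    (constants at 40 °C)

In midnight the exchange of intermediate and target relaxes, both ways together, with a half-life of 0.267 h, far shorter than the 18 h forward half-life of the intermediate's loss to isomer at 3.00 h. Dusk's target falls after the cooling, from 24.2 % at 0.667 h to 17.8 % at 3.00 h, and my 77.6 % for dusk stands above the flask's 71.2 %. For midnight read at 2.0 h, clock times time gives a ratio of 0.129, hence a share of 88.6 %, and that flask stands at 88.0 %.

(The data were computed from invented constants; noise was put on by code.)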